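Ring A is made last: it is disconnected across C4a–C5 and C8–C8a and grown onto an enantiopure ring C by a Diels–Alder benzannulation. The step exploits the fact that ring A shares only its C4a–C8a edge with ring C, while C5 to C8 carry nothing but O7 and the C8 side chain. A (2S)-2-aryl-5-(phenylsulfinyl)-2,3-dihydropyran-4-one (its C=C becomes C4a=C8a) therefore takes up a 1-methoxy-3-silyloxy diene whose nucleophilic terminus already bears the (R)-configured chain, and loss of benzenesulfenic acid and methoxytrimethylsilane aromatises the new ring in the same operation. C2 and C2'' are set beforehand by separate catalytic steps, one in each fragment.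

Key step: step 14

Remarks: atom labels follow flavanone numbering (O1, C2 to C4, C4a, C5 to C8, C8a; C2'' is the carbinol carbon of the C8 chain). Ar = 4-(tert-butyldimethylsilyloxy)-3,5-bis(3-methylbut-2-en-1-yl)phenyl, TBS = tert-butyldimethylsilyl, TMS = trimethylsilyl.

Assumption: the titanium catalyst made from (S)-BINOL is taken to direct the diene to the Si face of aldehyde 4, as this catalyst family does in other additions to aryl aldehydes; should the pyranone prove to be (2R), (R)-BINOL is used instead.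

Step 1
Reactants: 1 4-hydroxybenzaldehyde; 2 prenyl bromide
Product: 3 4-hydroxy-3,5-bis(3-methylbut-2-en-1-yl)benzaldehyde
Conditions: 2 (2.5 equiv), 10% aq. KOH, 0 °C to rt
Reagents that add atoms: none
Why: In water the phenoxide oxygen is hydrogen-bonded, so the ambident anion is allylated at carbon (phenoxide C-alkylation), and with the para position blocked both ortho positions should take up a prenyl group; modest selectivity over O- and mono-alkylation is tolerable in a first step on commodity materials.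

Step 2
Reactants: 3 4-hydroxy-3,5-bis(3-methylbut-2-en-1-yl)benzaldehyde
Product: 4 4-(tert-butyldimethylsilyloxy)-3,5-bis(3-methylbut-2-en-1-yl)benzaldehyde (ArCHO)
Conditions: TBSCl, imidazole, DMF, rt
Reagents that add atoms: tert-butyldimethylsilyl chloride, CC(C)(C)[Si](C)(C)Cl
Why: Standard O-silylation of a phenol, which masks the acidic OH for the Lewis acid, base and organometallic steps that follow.

Step 3
Reactants: 4 ArCHO; 5 (E)-1-methoxy-3-(trimethylsilyloxy)buta-1,3-diene
Product: 7 (2S)-2-Ar-2,3-dihydro-4H-pyran-4-one, via silylated aldol adduct 6 (not isolated)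
Conditions: Ti(OiPr)4 (10 mol%), (S)-BINOL (20 mol%), 4 Å MS, Et2O, −20 °C; then CF3CO2H, CH2Cl2, 0 °C
Reagents that add atoms: none
Why: Catalytic asymmetric hetero-Diels–Alder reaction in its Mukaiyama aldol and cyclisation form, in which the chiral titanium BINOLate binds the aldehyde and leaves its Si face open to the diene so that C2 is set as S, and brief acid treatment closes ring C by addition–elimination with loss of methanol.

Step 4
Reactants: 7 (2S)-2-Ar-2,3-dihydro-4H-pyran-4-one
Product: 8 (2S)-2-Ar-5-iodo-2,3-dihydro-4H-pyran-4-one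
Conditions: I2, pyridine, CH2Cl2, 0 °C to rt
Reagents that add atoms: iodine, II
Why: α-Iodination of a cyclic enone with iodine and pyridine attacks only the nucleophilic α-carbon of the vinylogous ester (future C4a) and should leave the prenyl alkenes, the silyl ether and C2 untouched.

Step 5
Reactants: 8 (2S)-2-Ar-5-iodo-2,3-dihydro-4H-pyran-4-one
Product: 9 (2S)-2-Ar-5-(phenylsulfanyl)-2,3-dihydro-4H-pyran-4-one
Conditions: PhSH, Pd2(dba)3 (2.5 mol%), Xantphos (5 mol%), iPr2NEt, 1,4-dioxane, 60 °C
Reagents that add atoms: thiophenol, Sc1ccccc1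
Why: Palladium-catalysed C–S cross-coupling of an alkenyl iodide with a thiol (oxidative addition of zerovalent palladium, thiolate exchange, reductive elimination) under a weak amine base that should not open ring C or epimerise C2.

Step 6
Reactants: 9 (2S)-2-Ar-5-(phenylsulfanyl)-2,3-dihydro-4H-pyran-4-one
Product: 10 (2S)-2-Ar-5-(phenylsulfinyl)-2,3-dihydro-4H-pyran-4-one (both configurations at sulfur)
Conditions: mCPBA (1.0 equiv), CH2Cl2, −78 °C
Reagents that add atoms: 3-chloroperoxybenzoic acid, O=C(OO)c1cccc(Cl)c1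
Why: Sulfide-to-sulfoxide oxidation with one equivalent of peracid at low temperature, where sulfur reacts far faster than the trisubstituted prenyl alkenes; the configuration at sulfur is irrelevant because the group is expelled in step 14.

Step 7
Reactants: 11 methyl 4-chloro-4-oxobutanoate
Product: 12 methyl 5-methyl-4-oxohex-5-enoate
Conditions: CH2=C(CH3)MgBr, ZnCl2, THF, 0 °C; then 11, Pd(PPh3)4 (3 mol%), 0 °C to rt
Reagents that add atoms: isopropenylmagnesium bromide, C=C(C)[Mg]Br
Why: Negishi acylation, in which the alkenylzinc reagent made in the flask couples with the acid chloride under zerovalent palladium catalysis without attacking the methyl ester or the enone formed.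

Step 8
Reactants: 12 methyl 5-methyl-4-oxohex-5-enoate
Product: 14 (5R)-5-(prop-1-en-2-yl)dihydrofuran-2(3H)-one, via hydroxy ester 13 (not isolated)
Conditions: (S)-Me-CBS (10 mol%), catecholborane, toluene, −78 °C; then TsOH (cat.), CH2Cl2, rt
Reagents that add atoms: none
Why: Corey–Bakshi–Shibata reduction, in which the ketone binds to the (S)-oxazaborolidine with the isopropenyl group as the large substituent so that hydride delivery gives the (R)-alcohol (C2''), after which the γ-hydroxy ester lactonises under acid catalysis.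

Step 9
Reactants: 14 (5R)-5-(prop-1-en-2-yl)dihydrofuran-2(3H)-one
Product: 15 (4R)-4-hydroxy-N-methoxy-N,5-dimethylhex-5-enamide
Conditions: MeNHOMe·HCl, AlMe3, CH2Cl2, 0 °C to rt
Reagents that add atoms: N,O-dimethylhydroxylamine hydrochloride, CNOC.Cl
Why: Aluminium amide aminolysis of a lactone opens the ring to the N-methoxy-N-methylamide (Weinreb amide) without touching the stereocentre.

Step 10
Reactants: 15 (4R)-4-hydroxy-N-methoxy-N,5-dimethylhex-5-enamide
Product: 16 (4R)-4-(tert-butyldimethylsilyloxy)-N-methoxy-N,5-dimethylhex-5-enamide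
Conditions: TBSCl, imidazole, DMF, rt
Reagents that add atoms: tert-butyldimethylsilyl chloride, CC(C)(C)[Si](C)(C)Cl
Why: Standard silylation of a secondary alcohol, which also prevents relactonisation.

Step 11
Reactants: 16 (4R)-4-(tert-butyldimethylsilyloxy)-N-methoxy-N,5-dimethylhex-5-enamide
Product: 17 (6R)-6-(tert-butyldimethylsilyloxy)-7-methyloct-7-en-1-yn-3-one
Conditions: HC≡CMgBr, THF, −20 to 0 °C; cold 1 M HCl quench
Reagents that add atoms: ethynylmagnesium bromide, C#C[Mg]Br
Why: Weinreb ketone synthesis, in which the chelated tetrahedral adduct persists until the cold acidic quench, so the alkynyl Grignard reagent adds once and the liberated amine cannot add to the ynone.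

Step 12
Reactants: 17 (6R)-6-(tert-butyldimethylsilyloxy)-7-methyloct-7-en-1-yn-3-one
Product: 18 (1E,6R)-6-(tert-butyldimethylsilyloxy)-1-methoxy-7-methylocta-1,7-dien-3-one
Conditions: MeOH (5 equiv), DABCO (10 mol%), CH2Cl2, 0 °C
Reagents that add atoms: methanol, CO
Why: Amine-catalysed conjugate addition of methanol to a terminal ynone (oxa-Michael addition) should give the thermodynamically preferred (E)-β-methoxy enone.

Step 13
Reactants: 18 (1E,6R)-6-(tert-butyldimethylsilyloxy)-1-methoxy-7-methylocta-1,7-dien-3-one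
Product: 19 (1E,3Z,6R)-6-(tert-butyldimethylsilyloxy)-1-methoxy-7-methyl-3-(trimethylsilyloxy)octa-1,3,7-triene
Conditions: TMSOTf, Et3N, Et2O, 0 °C; pentane, filtration under argon; used at once
Reagents that add atoms: trimethylsilyl trifluoromethanesulfonate, C[Si](C)(C)OS(=O)(=O)C(F)(F)F
Why: Soft enolisation and O-silylation of the only enolisable α-position of the vinylogous ester gives the cross-conjugated silyl dienol ether, the (3Z)-isomer (chain trans to the methoxyvinyl group) being favoured on steric grounds as in other 4-substituted 1-methoxy-3-silyloxy dienes.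

Step 14
Reactants: 10 (2S)-2-Ar-5-(phenylsulfinyl)-2,3-dihydro-4H-pyran-4-one; 19 (1E,3Z,6R)-6-(tert-butyldimethylsilyloxy)-1-methoxy-7-methyl-3-(trimethylsilyloxy)octa-1,3,7-triene
Product: 22 (2S)-2-Ar-8-[(2R)-2-(tert-butyldimethylsilyloxy)-3-methylbut-3-en-1-yl]-7-hydroxychroman-4-one, via cycloadduct 20 (not isolated), via methoxy dihydroflavanone 21 (not isolated)
Conditions: 19 (2 equiv), toluene, 90 °C, argon; then PPTS (cat.), CH2Cl2/MeOH, rt
Reagents that add atoms: none
Why: In a thermal, asynchronous [4+2] cycloaddition the silyl enol ether terminus of 19 (future C8) attacks the β-carbon of the α-sulfinyl enone in 10 (future C8a) and the methoxy-bearing terminus (future C5) closes onto the α-carbon (future C4a), giving adduct 20. The closest known reaction type is the Diels–Alder benzannulation of 1-methoxy-3-silyloxy dienes with 2-sulfinyl enones and 3-sulfinylchromones, in which sulfenic acid and methanol are lost after the cycloaddition. Ring A closes as a six-membered carbocycle by this suprafacial cycloaddition, which leaves the sulfinyl group and H-8a cis, so thermal syn elimination of PhSOH restores C4a=C8a (21), and acid-promoted loss of MeOSiMe3 then leaves the aromatic ring with the free C7 phenol. No new stereocentre survives, because C4a, C5, C8 and C8a all end up sp2, so endo/exo and facial selectivity are irrelevant and C2 and C2'' are only carried through. The step needs regioselectivity alone: the oxygen donors on C5 and C7 make C8 the nucleophilic end, the C4 carbonyl and the sulfinyl group make C8a the electrophilic end, and the 3Z geometry keeps the chain on the outside so that the s-cis conformer is accessible.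

Step 15
Reactants: 22 (2S)-2-Ar-8-[(2R)-2-(tert-butyldimethylsilyloxy)-3-methylbut-3-en-1-yl]-7-hydroxychroman-4-one
Product: 23 (2S)-7-hydroxy-2-[4-hydroxy-3,5-bis(3-methylbut-2-en-1-yl)phenyl]-8-[(2R)-2-hydroxy-3-methylbut-3-en-1-yl]chroman-4-one
Conditions: TBAF/AcOH (1:1), THF, 0 °C to rt
Reagents that add atoms: none
Why: Fluoride-mediated cleavage of the aryl and the secondary silyl ether, buffered with acetic acid so that the flavanone should not open to the chalcone and C2 is not epimerised.

Compound list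

1 | 4-hydroxybenzaldehyde | O=Cc1ccc(O)cc1 | starting material
2 | prenyl bromide (1-bromo-3-methylbut-2-ene) | CC(C)=CCBr | starting material
3 | 4-hydroxy-3,5-bis(3-methylbut-2-en-1-yl)benzaldehyde | O=Cc1cc(CC=C(C)C)c(O)c(CC=C(C)C)c1 | intermediate
4 | 4-(tert-butyldimethylsilyloxy)-3,5-bis(3-methylbut-2-en-1-yl)benzaldehyde | O=Cc1cc(CC=C(C)C)c(O[Si](C)(C)C(C)(C)C)c(CC=C(C)C)c1 | intermediate
5 | (E)-1-methoxy-3-(trimethylsilyloxy)buta-1,3-diene | CO/C=C/C(=C)O[Si](C)(C)C | starting material
6 | (1E,5S)-5-Ar-1-methoxy-5-(trimethylsilyloxy)pent-1-en-3-one | CO/C=C/C(=O)C[C@H](O[Si](C)(C)C)c1cc(CC=C(C)C)c(O[Si](C)(C)C(C)(C)C)c(CC=C(C)C)c1 | intermediate (not isolated)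
7 | (2S)-2-Ar-2,3-dihydro-4H-pyran-4-one | O=C1C[C@@H](c2cc(CC=C(C)C)c(O[Si](C)(C)C(C)(C)C)c(CC=C(C)C)c2)OC=C1 | intermediate
8 | (2S)-2-Ar-5-iodo-2,3-dihydro-4H-pyran-4-one | O=C1C[C@@H](c2cc(CC=C(C)C)c(O[Si](C)(C)C(C)(C)C)c(CC=C(C)C)c2)OC=C1I | intermediate
9 | (2S)-2-Ar-5-(phenylsulfanyl)-2,3-dihydro-4H-pyran-4-one | O=C1C[C@@H](c2cc(CC=C(C)C)c(O[Si](C)(C)C(C)(C)C)c(CC=C(C)C)c2)OC=C1Sc1ccccc1 | intermediate
10 | (2S)-2-Ar-5-(phenylsulfinyl)-2,3-dihydro-4H-pyran-4-one, either configuration at sulfur | O=C1C[C@@H](c2cc(CC=C(C)C)c(O[Si](C)(C)C(C)(C)C)c(CC=C(C)C)c2)OC=C1S(=O)c1ccccc1 | intermediate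
11 | methyl 4-chloro-4-oxobutanoate | COC(=O)CCC(=O)Cl | starting material
12 | methyl 5-methyl-4-oxohex-5-enoate | C=C(C)C(=O)CCC(=O)OC | intermediate
13 | methyl (4R)-4-hydroxy-5-methylhex-5-enoate | C=C(C)[C@H](O)CCC(=O)OC | intermediate (not isolated)
14 | (5R)-5-(prop-1-en-2-yl)dihydrofuran-2(3H)-one | C=C(C)[C@H]1CCC(=O)O1 | intermediate
15 | (4R)-4-hydroxy-N-methoxy-N,5-dimethylhex-5-enamide | C=C(C)[C@H](O)CCC(=O)N(C)OC | intermediate
16 | (4R)-4-(tert-butyldimethylsilyloxy)-N-methoxy-N,5-dimethylhex-5-enamide | C=C(C)[C@H](O[Si](C)(C)C(C)(C)C)CCC(=O)N(C)OC | intermediate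
17 | (6R)-6-(tert-butyldimethylsilyloxy)-7-methyloct-7-en-1-yn-3-one | C=C(C)[C@H](O[Si](C)(C)C(C)(C)C)CCC(=O)C#C | intermediate
18 | (1E,6R)-6-(tert-butyldimethylsilyloxy)-1-methoxy-7-methylocta-1,7-dien-3-one | C=C(C)[C@H](O[Si](C)(C)C(C)(C)C)CCC(=O)/C=C/OC | intermediate
19 | (1E,3Z,6R)-6-(tert-butyldimethylsilyloxy)-1-methoxy-7-methyl-3-(trimethylsilyloxy)octa-1,3,7-triene | CO/C=C/C(O[Si](C)(C)C)=C/C[C@@H](O[Si](C)(C)C(C)(C)C)C(C)=C | intermediate
20 | Diels–Alder adduct: (2S)-2-Ar-5-methoxy-4a-(phenylsulfinyl)-7-(trimethylsilyloxy)-8-[(2R)-2-(tert-butyldimethylsilyloxy)-3-methylbut-3-en-1-yl]-4a,5,8,8a-tetrahydrochroman-4-one, mixture of diastereomers at C4a, C5, C8, C8a and sulfur | COC1C=C(O[Si](C)(C)C)C(C[C@@H](O[Si](C)(C)C(C)(C)C)C(C)=C)C2O[C@H](c3cc(CC=C(C)C)c(O[Si](C)(C)C(C)(C)C)c(CC=C(C)C)c3)CC(=O)C12S(=O)c1ccccc1 | intermediate (not isolated)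
21 | (2S)-2-Ar-5-methoxy-7-(trimethylsilyloxy)-8-[(2R)-2-(tert-butyldimethylsilyloxy)-3-methylbut-3-en-1-yl]-5,8-dihydrochroman-4-one (C4a=C8a restored), mixture at C5 and C8 | COC1C=C(O[Si](C)(C)C)C(C[C@@H](O[Si](C)(C)C(C)(C)C)C(C)=C)C2=C1C(=O)C[C@@H](c1cc(CC=C(C)C)c(O[Si](C)(C)C(C)(C)C)c(CC=C(C)C)c1)O2 | intermediate (not isolated)
22 | (2S)-2-Ar-8-[(2R)-2-(tert-butyldimethylsilyloxy)-3-methylbut-3-en-1-yl]-7-hydroxychroman-4-one | C=C(C)[C@H](O[Si](C)(C)C(C)(C)C)Cc1c(O)ccc2c1O[C@H](c1cc(CC=C(C)C)c(O[Si](C)(C)C(C)(C)C)c(CC=C(C)C)c1)CC2=O | intermediate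
23 | (2S)-7-hydroxy-2-[4-hydroxy-3,5-bis(3-methylbut-2-en-1-yl)phenyl]-8-[(2R)-2-hydroxy-3-methylbut-3-en-1-yl]chroman-4-one | C=C(C)[C@H](O)Cc1c(O)ccc2c1O[C@H](c1cc(CC=C(C)C)c(O)c(CC=C(C)C)c1)CC2=O | target

Total step count: 15.
Longest linear sequence: 9 steps (steps 7 to 13, then 14 and 15); the ring B and ring C branch (steps 1 to 6) joins at step 14.

Steps most likely to fail

1. Step 14. The cycloaddition to the donor-substituted (push–pull) alkene may be slower than thermal or acid-induced decay of the terminally substituted diene. The sulfenic acid may also be expelled toward C5 instead of C8a, after which aromatisation would cleave the C8a–O1 bond and open ring C. Fallback (ring A taken from a resorcinol ketone and ring C closed last by the chalcone route; sets out from phenol 3 and prenyl bromide 2, comes back at target 23):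
   - Phenol 3 is protected as methoxymethyl ether F1 (MOMCl, iPr2NEt).
   - Commercial 2,4-dihydroxyacetophenone is C-prenylated with 2 in aqueous KOH to 3-prenyl ketone F2, and both phenols are masked as bis(methoxymethyl) ether F3 (NaH, MOMCl).
   - Shi epoxidation with the D-fructose-derived ketone and KHSO5 should give (R)-epoxide F4.
   - Diethylaluminium 2,2,6,6-tetramethylpiperidide (from Et2AlCl and the lithium amide, in excess because the ketone is enolised) isomerises it to (R)-allylic alcohol F5, the C–O bond at C2'' staying intact.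
   - Claisen–Schmidt condensation of F5 with F1 (KOH, EtOH) gives chalcone F6, and dilute HCl in MeOH removes the three acetals to give trihydroxychalcone F7.
   - NaOAc in hot EtOH closes ring C by oxa-Michael addition to target 23 together with its C2 epimer F8. The two are diastereomers and are separated by preparative HPLC, and F8 is recycled through F7 under the same conditions.

2. Step 3. The electron-rich aryl aldehyde may be activated too weakly by the titanium catalyst, so conversion stalls or an uncatalysed pathway erodes the facial selectivity at C2. Fallback (reagent-controlled aldol addition instead of catalysis; sets out from aldehyde 4, comes back at pyranone 7): (E)-4-methoxybut-3-en-2-one is converted into its boron enolate with (+)-Ipc2BCl and iPr2NEt (Et2O, −78 °C; the reagent enantiomer expected to attack the Si face of the aldehyde) and added to 4 to give β-hydroxy enone F9, which PPTS or CF3CO2H cyclises to 7 with loss of methanol.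

3. Step 5. Thiolate may attack C6 and open ring C, or reduce the C–I bond, faster than the catalytic coupling turns over. Fallback (sulfur introduced by enolate sulfenylation and the double bond restored afterwards; sets out from pyranone 7, comes back at sulfide 9): conjugate reduction of 7 with LiBH(s-Bu)3 (THF, −78 °C) gives the C4–C5 enolate regiospecifically, which is sulfenylated with S-phenyl benzenethiosulfonate to α-phenylthio ketone F10. N-chlorosuccinimide chlorinates the sulfur-bearing carbon to α-chloro sulfide F11, which loses HCl toward C6, the only position with β-hydrogens, to give 9.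

Further compounds

F1 | step 14 | 4-(methoxymethoxy)-3,5-bis(3-methylbut-2-en-1-yl)benzaldehyde | O=Cc1cc(CC=C(C)C)c(OCOC)c(CC=C(C)C)c1
F2 | step 14 | 1-[2,4-dihydroxy-3-(3-methylbut-2-en-1-yl)phenyl]ethan-1-one | CC(=O)c1ccc(O)c(CC=C(C)C)c1O
F3 | step 14 | 1-[2,4-bis(methoxymethoxy)-3-(3-methylbut-2-en-1-yl)phenyl]ethan-1-one | CC(=O)c1ccc(OCOC)c(CC=C(C)C)c1OCOC
F4 | step 14 | 1-[3-{[(2R)-3,3-dimethyloxiran-2-yl]methyl}-2,4-bis(methoxymethoxy)phenyl]ethan-1-one | CC(=O)c1ccc(OCOC)c(C[C@H]2OC2(C)C)c1OCOC
F5 | step 14 | 1-[3-[(2R)-2-hydroxy-3-methylbut-3-en-1-yl]-2,4-bis(methoxymethoxy)phenyl]ethan-1-one | C=C(C)[C@H](O)Cc1c(OCOC)ccc(C(C)=O)c1OCOC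
F6 | step 14 | (2E)-1-[3-[(2R)-2-hydroxy-3-methylbut-3-en-1-yl]-2,4-bis(methoxymethoxy)phenyl]-3-[4-(methoxymethoxy)-3,5-bis(3-methylbut-2-en-1-yl)phenyl]prop-2-en-1-one | C=C(C)[C@H](O)Cc1c(OCOC)ccc(C(=O)/C=C/c2cc(CC=C(C)C)c(OCOC)c(CC=C(C)C)c2)c1OCOC
F7 | step 14 | (2E)-1-[2,4-dihydroxy-3-[(2R)-2-hydroxy-3-methylbut-3-en-1-yl]phenyl]-3-[4-hydroxy-3,5-bis(3-methylbut-2-en-1-yl)phenyl]prop-2-en-1-one | C=C(C)[C@H](O)Cc1c(O)ccc(C(=O)/C=C/c2cc(CC=C(C)C)c(O)c(CC=C(C)C)c2)c1O
F8 | step 14 | (2R)-7-hydroxy-2-[4-hydroxy-3,5-bis(3-methylbut-2-en-1-yl)phenyl]-8-[(2R)-2-hydroxy-3-methylbut-3-en-1-yl]chroman-4-one | C=C(C)[C@H](O)Cc1c(O)ccc2c1O[C@@H](c1cc(CC=C(C)C)c(O)c(CC=C(C)C)c1)CC2=O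
F9 | step 3 | (1E,5S)-5-Ar-5-hydroxy-1-methoxypent-1-en-3-one | CO/C=C/C(=O)C[C@H](O)c1cc(CC=C(C)C)c(O[Si](C)(C)C(C)(C)C)c(CC=C(C)C)c1
F10 | step 5 | (2S)-2-Ar-5-(phenylsulfanyl)tetrahydro-4H-pyran-4-one, mixture at C5 | O=C1C[C@@H](c2cc(CC=C(C)C)c(O[Si](C)(C)C(C)(C)C)c(CC=C(C)C)c2)OCC1Sc1ccccc1
F11 | step 5 | (2S)-2-Ar-5-chloro-5-(phenylsulfanyl)tetrahydro-4H-pyran-4-one, mixture at C5 | O=C1C[C@@H](c2cc(CC=C(C)C)c(O[Si](C)(C)C(C)(C)C)c(CC=C(C)C)c2)OCC1(Cl)Sc1ccccc1
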